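**Retrosynthetic overview**

1. Benzofuran numbering is used (O1, C2, C3, C3a, C4–C7, C7a; ring A the carbocycle, ring B the dihydrofuran). The strategy rests on the fact that both C-prenyl groups, on quaternary C3a and on C7, stand ortho to a ring-A oxygen (O4 and O6). Both C–CH2 bonds are therefore cut back to O-(1,1-dimethylallyl) ethers of the aromatic dihydrobenzofuran 13 (double Claisen shift, the second one dearomative).
2. Ring B of 13 is opened at O1–C2: 5-exo epoxide opening by the phenoxide para to the acyl group. That oxygen is unmasked from a TIPS ether only after O4 and O6 already carry their tert-allyl ethers, so closure can only go through O1. C2 comes from a Shi epoxidation of a C-prenyl group.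
3. Ring A is the phloroglucinol ring throughout: Friedel–Crafts acylation, mono C-prenylation, para-selective silylation, bis O-tert-prenylation.
4. Order of ring events: ring A (from phloroglucinol), then ring B (step 7), then dearomatisation of ring A with creation of C3a (step 8).

Key step: step 8

Remark: the D-fructose-derived Shi ketone is assumed to give the (R)-epoxide of an ArCH2–CH=CMe2 unit, its usual sense for trisubstituted olefins; SN2 ring closure then inverts this centre to (S)-C2.

**Step 1**
Reactants: 1 phloroglucinol; 2 isovaleryl chloride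
Product: 3 1-(2,4,6-trihydroxyphenyl)-3-methylbutan-1-one (phlorisovalerophenone)
Conditions: AlCl3 (3–4 equiv), PhNO2, 60 °C; aqueous acidic work-up
Reagents that add atoms: none
Why: Friedel–Crafts acylation of a symmetric, strongly activated arene whose three ring CH positions are equivalent, the first acyl group deactivating the ring against a second acylation.

**Step 2**
Reactants: 3 phlorisovalerophenone; 4 prenyl bromide
Product: 5 3-methyl-1-[2,4,6-trihydroxy-3-(3-methylbut-2-en-1-yl)phenyl]butan-1-one
Conditions: prenyl bromide (0.9 equiv), 10% aq KOH, 0 °C; acidic work-up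
Reagents that add atoms: none
Why: C-alkylation of the ambident acylphloroglucinolate (enolate-type SN2 alkylation) is favoured over O-alkylation in water, the two free ring carbons are equivalent so only one mono-prenyl isomer can form, and a small deficit of bromide holds back the second prenylation.

**Step 3**
Reactants: 5 mono-C-prenyl acylphloroglucinol
Product: 6 1-[2,6-dihydroxy-3-(3-methylbut-2-en-1-yl)-4-(triisopropylsilyloxy)phenyl]-3-methylbutan-1-one
Conditions: TIPSCl (1.05 equiv), imidazole, DMF, 0 °C
Reagents that add atoms: chlorotriisopropylsilane (TIPSCl), CC(C)[Si](Cl)(C(C)C)C(C)C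
Why: Site-selective O-silylation, since the hydroxyl para to the acyl group is the most acidic and is not held in the hydrogen bond to the ketone, while the bulk of TIPS disfavours a second silylation and makes the aryl silyl ether robust to the basic steps that follow.

**Step 4**
Reactants: 7 2-methylbut-3-en-2-ol
Product: 8 tert-butyl 2-methylbut-3-en-2-yl carbonate
Conditions: n-BuLi, THF, −78 °C; then Boc2O, −78 °C to rt
Reagents that add atoms: di-tert-butyl dicarbonate (Boc2O), CC(C)(C)OC(=O)OC(=O)OC(C)(C)C
Why: Acylation of the lithium alkoxide of a tertiary allylic alcohol with Boc2O is the standard way to the mixed tertiary allyl carbonate.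

**Step 5**
Reactants: 6 para-TIPS ether; 8 tert-butyl 2-methylbut-3-en-2-yl carbonate
Product: 10 1-[2,6-bis(2-methylbut-3-en-2-yloxy)-3-(3-methylbut-2-en-1-yl)-4-(triisopropylsilyloxy)phenyl]-3-methylbutan-1-one, via mono-ether 9 (not isolated)
Conditions: 8 (2.5 equiv), Pd(PPh3)4 (5 mol%), 4 Å MS, THF, 0 °C; product kept below 30 °C
Reagents that add atoms: none
Why: Tsuji–Trost O-allylation, in which zerovalent palladium ionises the carbonate to a π-(1,1-dimethylallyl)palladium complex and (after loss of CO2) tert-butoxide that deprotonates the phenol, the phenoxide then attacking the more substituted allyl terminus under kinetic control at 0 °C to give the tertiary ethers, the less hindered hydroxyl first and the hydrogen-bonded one second.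

**Step 6**
Reactants: 10 bis(tert-allyl) ether
Product: 11 1-[3-{[(2R)-3,3-dimethyloxiran-2-yl]methyl}-2,6-bis(2-methylbut-3-en-2-yloxy)-4-(triisopropylsilyloxy)phenyl]-3-methylbutan-1-one
Conditions: 1,2:4,5-di-O-isopropylidene-β-D-erythro-2,3-hexodiulo-2,6-pyranose (D-fructose-derived Shi ketone, 0.3 equiv), Oxone (2KHSO5·KHSO4·K2SO4), K2CO3, Bu4NHSO4, Na2B4O7 buffer, MeCN/CH2(OMe)2/H2O, 0 °C
Reagents that add atoms: potassium peroxymonosulfate (KHSO5, active component of Oxone), [K+].[O-]S(=O)(=O)OO
Why: Shi asymmetric epoxidation, in which the chiral dioxirane attacks the electron-rich trisubstituted prenyl olefin far faster than the two hindered monosubstituted vinyl groups and its spiro transition state should deliver oxygen to the face that gives the (R)-epoxide, the fully O-capped, acyl-deactivated arene being inert to the oxidant.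

**Step 7**
Reactants: 11 (R)-epoxide
Product: 13 1-[(2S)-2-(2-hydroxypropan-2-yl)-4,6-bis(2-methylbut-3-en-2-yloxy)-2,3-dihydro-1-benzofuran-5-yl]-3-methylbutan-1-one, via epoxy phenoxide 12 (not isolated)
Conditions: Bu4NF (1.1 equiv), THF, 0 °C to rt; then H2O
Reagents that add atoms: none
Why: Fluoride desilylation frees the only available oxygen nucleophile, the para-phenoxide, which opens the epoxide by 5-exo-tet SN2 attack at the secondary carbon with inversion (R epoxide to S at C2), basic conditions disfavouring 6-endo attack at the tertiary carbon and the capped O4 and O6 fixing the regiochemistry of ring B.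

**Step 8**
Reactants: 13 bis(1,1-dimethylallyl) ether of the dihydrobenzofuran
Product: 15 (2S,3aS)-6-hydroxy-2-(2-hydroxypropan-2-yl)-5-(3-methylbutanoyl)-3a,7-bis(3-methylbut-2-en-1-yl)-3,3a-dihydro-1-benzofuran-4(2H)-one (CNP0203294.1), via C7-prenyl phenol 14 (not isolated)
Conditions: PhMe (degassed, base-washed glass), 110 °C, sealed tube
Reagents that add atoms: none
Why: Heating should trigger two consecutive concerted, chair-like [3,3] sigmatropic shifts of the tertiary allyl aryl ethers, each handing its CH2 terminus to an ortho carbon: the O6 ether goes to C7 and the dienone tautomerises to phenol 14, then the O4 ether goes to C3a, where the dienone cannot rearomatise and stays as the hydrogen-bonded enol of the triketone, 15. The closest known reaction is the aromatic Claisen rearrangement of aryl 1,1-dimethylallyl ethers, including its dearomative ortho variant onto an already substituted carbon of an acylphloroglucinol (gem-prenylation as in the lupulone series). No ring is closed; only the bonds C7–CH2 and C3a–CH2 are formed. The one new stereocentre, quaternary C3a, is controlled by the C2 stereocentre: the hydroxyisopropyl group screens its own face of ring B, so the allyl unit should add anti to it and give the 2,3a-trans (2S,3aS) isomer, and the reversibility of a shift onto a substituted carbon may let this isomer build up. The step needs the C7 shift to come first and both shifts to avoid C5: C7 is the only hydrogen-bearing, least hindered ortho carbon and its product aromatises irreversibly, while a shift to the acyl-bearing C5 gives a non-enolisable triketone that can only return to the ether. Neutral, acid-free conditions are chosen so that the tertiary ethers rearrange rather than ionise with loss of isoprene.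

**Compound list**

1 | phloroglucinol | Oc1cc(O)cc(O)c1 | starting material
2 | isovaleryl chloride | CC(C)CC(Cl)=O | starting material
3 | 1-(2,4,6-trihydroxyphenyl)-3-methylbutan-1-one | CC(C)CC(=O)c1c(O)cc(O)cc1O | intermediate
4 | prenyl bromide | CC(C)=CCBr | starting material
5 | 3-methyl-1-[2,4,6-trihydroxy-3-(3-methylbut-2-en-1-yl)phenyl]butan-1-one | CC(C)CC(=O)c1c(O)cc(O)c(CC=C(C)C)c1O | intermediate
6 | 1-[2,6-dihydroxy-3-(3-methylbut-2-en-1-yl)-4-(triisopropylsilyloxy)phenyl]-3-methylbutan-1-one | CC(C)CC(=O)c1c(O)cc(O[Si](C(C)C)(C(C)C)C(C)C)c(CC=C(C)C)c1O | intermediate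
7 | 2-methylbut-3-en-2-ol | CC(C)(O)C=C | starting material
8 | tert-butyl 2-methylbut-3-en-2-yl carbonate | CC(C)(C)OC(=O)OC(C)(C)C=C | intermediate
9 | 1-[2-hydroxy-6-(2-methylbut-3-en-2-yloxy)-3-(3-methylbut-2-en-1-yl)-4-(triisopropylsilyloxy)phenyl]-3-methylbutan-1-one (mono-ether at the hydroxyl not flanked by the prenyl group) | CC(C)CC(=O)c1c(OC(C)(C)C=C)cc(O[Si](C(C)C)(C(C)C)C(C)C)c(CC=C(C)C)c1O | intermediate
10 | 1-[2,6-bis(2-methylbut-3-en-2-yloxy)-3-(3-methylbut-2-en-1-yl)-4-(triisopropylsilyloxy)phenyl]-3-methylbutan-1-one | CC(C)CC(=O)c1c(OC(C)(C)C=C)cc(O[Si](C(C)C)(C(C)C)C(C)C)c(CC=C(C)C)c1OC(C)(C)C=C | intermediate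
11 | 1-[3-{[(2R)-3,3-dimethyloxiran-2-yl]methyl}-2,6-bis(2-methylbut-3-en-2-yloxy)-4-(triisopropylsilyloxy)phenyl]-3-methylbutan-1-one | CC(C)CC(=O)c1c(OC(C)(C)C=C)cc(O[Si](C(C)C)(C(C)C)C(C)C)c(C[C@H]2OC2(C)C)c1OC(C)(C)C=C | intermediate
12 | 1-[3-{[(2R)-3,3-dimethyloxiran-2-yl]methyl}-4-hydroxy-2,6-bis(2-methylbut-3-en-2-yloxy)phenyl]-3-methylbutan-1-one (present in the flask as its tetrabutylammonium phenoxide) | CC(C)CC(=O)c1c(OC(C)(C)C=C)cc(O)c(C[C@H]2OC2(C)C)c1OC(C)(C)C=C | intermediate
13 | 1-[(2S)-2-(2-hydroxypropan-2-yl)-4,6-bis(2-methylbut-3-en-2-yloxy)-2,3-dihydro-1-benzofuran-5-yl]-3-methylbutan-1-one | CC(C)CC(=O)c1c(OC(C)(C)C=C)cc2O[C@H](C(C)(C)O)Cc2c1OC(C)(C)C=C | intermediate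
14 | 1-[(2S)-6-hydroxy-2-(2-hydroxypropan-2-yl)-4-(2-methylbut-3-en-2-yloxy)-7-(3-methylbut-2-en-1-yl)-2,3-dihydro-1-benzofuran-5-yl]-3-methylbutan-1-one | CC(C)CC(=O)c1c(O)c(CC=C(C)C)c2O[C@H](C(C)(C)O)Cc2c1OC(C)(C)C=C | intermediate
15 | (2S,3aS)-6-hydroxy-2-(2-hydroxypropan-2-yl)-5-(3-methylbutanoyl)-3a,7-bis(3-methylbut-2-en-1-yl)-3,3a-dihydro-1-benzofuran-4(2H)-one (CNP0203294.1; C2 hydroxyisopropyl and C3a prenyl on opposite faces of ring B) | CC(C)=CCC1=C2O[C@H](C(C)(C)O)C[C@]2(CC=C(C)C)C(=O)C(C(=O)CC(C)C)=C1O | target

**Step count**

Total: 8 steps. Longest linear sequence: 7 steps (steps 1, 2, 3, 5, 6, 7, 8); step 4 is a one-step side branch.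

**Steps most likely to fail**

Step 8. The dearomative shift may run with poor facial selectivity at C3a. It may also run ahead of the C7 shift, which would divert material towards C5-alkylated, non-enolisable products. Heating can further cause ionisation of the tertiary ethers with loss of isoprene. The fallback sets out from 13 and comes back at 15. Instead of heating, 13 is treated with Pd2(dba)3 and N,N'-[(1R,2R)-cyclohexane-1,2-diyl]bis[2-(diphenylphosphanyl)benzamide], or its (1S,2S) enantiomer, in THF at 0 °C to room temperature. Zerovalent palladium ionises each tertiary allyl aryl ether to a π-(1,1-dimethylallyl)palladium cation and the acylphloroglucinol-type aryloxide. The aryloxide is then C-alkylated at the unsubstituted allyl terminus (Tsuji–Trost allylation, dearomative at C3a), first at C7, the free and most nucleophilic ring carbon. The allyl unit then comes from a chiral metal complex and not through an intramolecular chair, so the ligand enantiomer can steer the face of C3a, and the dissociative mechanism removes the dependence on the order of the two transfers. No compound outside the main list is made; 14 is again the passing intermediate.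

Step 5. Alkylation of the hydrogen-bonded, doubly flanked hydroxyl may stall at mono-ether 9. Prolonged contact with the catalyst may also isomerise the branched ethers to linear prenyl ethers or lead to C-allylation of the ring. The fallback sets out from 6 and comes back at 10. Both phenols are O-alkylated with 3-chloro-3-methylbut-1-yne (DBU, CuCl2 cat., MeCN, 0 °C; copper acetylide pathway, O-selective and tolerant of hindered phenols) to give 1-[2,6-bis(2-methylbut-3-yn-2-yloxy)-3-(3-methylbut-2-en-1-yl)-4-(triisopropylsilyloxy)phenyl]-3-methylbutan-1-one F1. Semi-hydrogenation (H2, Pd/CaCO3 poisoned with Pb(OAc)2, quinoline, EtOAc) should then reduce the two alkynes to vinyl groups without touching the trisubstituted prenyl olefin, giving 10.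

Step 3. Silylation may occur at a hydroxyl ortho to the acyl group, or twice, which would leave the wrong oxygen free for ring closure later. The fallback sets out from 5 and comes back at 13; it gives up the protecting-group control and relies on the higher acidity of the para hydroxyl during cyclisation.
- Peracetylation (Ac2O, pyridine, DMAP cat.) gives 2-(3-methylbutanoyl)-4-(3-methylbut-2-en-1-yl)benzene-1,3,5-triyl triacetate F2.
- Shi epoxidation, as in step 6 but at the low end of the pH window to spare the aryl acetates, gives the (R)-epoxy triacetate, 2-{[(2R)-3,3-dimethyloxiran-2-yl]methyl}-4-(3-methylbutanoyl)benzene-1,3,5-triyl triacetate F3.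
- K2CO3 in MeOH removes the acetates; the most acidic, para-phenoxide should close ring B by 5-exo opening to give 1-[(2S)-4,6-dihydroxy-2-(2-hydroxypropan-2-yl)-2,3-dihydro-1-benzofuran-5-yl]-3-methylbutan-1-one F4.
- Bis O-tert-prenylation of F4 with 8 and Pd(PPh3)4 (THF, 0 °C) then gives 13; the tertiary alcohol does not react under these conditions.

**Further compounds**

F0 | step 8 | none | none
F1 | step 5 | 1-[2,6-bis(2-methylbut-3-yn-2-yloxy)-3-(3-methylbut-2-en-1-yl)-4-(triisopropylsilyloxy)phenyl]-3-methylbutan-1-one | CC(C)CC(=O)c1c(OC(C)(C)C#C)cc(O[Si](C(C)C)(C(C)C)C(C)C)c(CC=C(C)C)c1OC(C)(C)C#C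
F2 | step 3 | 2-(3-methylbutanoyl)-4-(3-methylbut-2-en-1-yl)benzene-1,3,5-triyl triacetate | CC(C)CC(=O)c1c(OC(C)=O)cc(OC(C)=O)c(CC=C(C)C)c1OC(C)=O
F3 | step 3 | 2-{[(2R)-3,3-dimethyloxiran-2-yl]methyl}-4-(3-methylbutanoyl)benzene-1,3,5-triyl triacetate | CC(C)CC(=O)c1c(OC(C)=O)cc(OC(C)=O)c(C[C@H]2OC2(C)C)c1OC(C)=O
F4 | step 3 | 1-[(2S)-4,6-dihydroxy-2-(2-hydroxypropan-2-yl)-2,3-dihydro-1-benzofuran-5-yl]-3-methylbutan-1-one | CC(C)CC(=O)c1c(O)cc2O[C@H](C(C)(C)O)Cc2c1O
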